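# Proposed total synthesis of CNP0132024.3 (an asbestinin diester) by a cyclopropane–aldehyde [3+2] annulation

## Analysis of the target

Atoms are numbered as in the asbestinins: C1–C14 are ring carbons, C15/C16 the arm closing the oxepane, C17 the methyl on C15, C18 the methyl on C3, C19 the exocyclic methylene on C7, C20 the methyl on C12. The target is a tetracycle: a cyclohexane (C1, C10–C14) cis-fused along C1–C10 to a tetrahydrofuran (C1, C2, O, C9, C10). The chain C3–C8 bridges C2 and C9 into an oxonane, and C3–O–C16–C15–C14 closes a trans-fused oxepane. The core carries ten stereocentres (1R, 2R, 3R, 4S, 9R, 10S, 11S, 12S, 14R, 15S) and the side chain one more (2′R). H1 and H10 are cis, and the C2 and C9 substituents are cis to each other on the tetrahydrofuran, pointing away from the cyclohexane. C9, the C11 oxygen and the C12 methyl lie on one face of the cyclohexane, while the C14 arm is trans to C2. The C3–O and C4–O bonds are related as the anti-addition product of a (Z)-C3=C4 alkene. The sensitive groups are two different esters (C4 acetate; C11 (R)-2-hydroxyoctanoate with a free α-hydroxyl, prone to hydrolysis and acyl shift) and the acid-sensitive 1,1-disubstituted C7=C19 alkene. The difficulty lies in the nine-membered ring, the quaternary C3, and the C14/C15 pair, which sits on the hindered side of a cis-fused bicycle. The strategy rests on the tetrahydrofuran: C9 lies between the ring oxygen and C10, and C1 lies between C2 and the cyclohexane carbon C14. C9 can therefore be the donor carbon and C1 the doubly acceptor-substituted carbon of a cyclopropane, with O–C2 supplied by an aldehyde.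

## Retrosynthetic reasoning

**Acyl groups and exocyclic alkene (43 ⇐ 42 ⇐ 41).** The free α-hydroxyl is unmasked last from silyl ether 42. The C7=C19 alkene is traced to the ring allylsilane 41, because protonation at C8 with loss of silicon places the double bond exocyclic without regiochemical choice. This keeps the acid-sensitive alkene out of all earlier steps.

**Oxonane (41 ⇐ 40).** The C7=C8 bond is cut by ring-closing metathesis. It is the only ring bond whose two ends can both be simple alkenes: the propenyl group on C9, which is the donor group of the key step, and a 1,1-disubstituted alkene on C6. Closing this ring last lets the cis C2/C9 relationship, the quaternary C3 and the finished oxepane preorganise the chain.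

**C6–C7 and the C11 ester (40 ⇐ 38 ⇐ 34 + 37).** The silylmethyl-substituted alkene is attached to C6 by an sp3–sp2 cross-coupling of primary iodide 38 through its zinc reagent 39. The C11 ester is cut to alcohol 34 and the protected acid 37.

**C11 configuration (34 ⇐ 33 ⇐ 32).** The natural (11S) alcohol is drawn from ketone 33 by hydride attack on the face that carries H10 and H12. That face is the unhindered one, since C9 and the C12 methyl flank the other. This allows C11 to be carried in the opposite configuration through the early part of the route (see the cyclopropane paragraph).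

**Oxepane and C3/C4 (30 ⇐ 29 ⇐ 28 ⇐ 27).** The O–C3 bond is cut. In the forward direction the C16 hydroxyl of 27 opens the C3–C4 epoxide 28 at its tertiary carbon with inversion. One alkene face thereby fixes both C3 and C4, and the C4 hydroxyl appears ready for acetylation. This is done before the oxonane exists, when only one other, less electron-rich alkene competes, no transannular alkene can intercept the epoxide, and the Z-alkene has a locked conformation.

**C14 arm (27 ⇐ 25 ⇐ 24 ⇐ 22).** C15 comes from hydroboration of the isopropenyl group of 25. The C14–C15 bond is formed by coupling the C14 radical derived from iodide 24 with an isopropenyl nucleophile. Any reagent that delivers hydrogen to an sp2 C14 would come from the open face and give the wrong epimer. A carbon group arriving on that face, anti to the C2 arm, gives the required trans arrangement. The iodide comes from the C14 ketone 22.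

**Key disconnection (22 ⇐ 21 ⇐ 14 + 20).** Removing the C1 ester leads to keto ester 21. Cutting O–C9 and C1–C2 splits it into the bicyclo[4.1.0]heptanone 14 and the (Z)-enal 20. One step thus forms the tetrahydrofuran, joins the two halves and sets C1, C2 and C9.

**Cyclopropane (14 ⇐ 13 ⇐ 12 ⇐ 10 ⇐ 9 ⇐ 7 ⇐ 5 ⇐ 4).** 14 comes from intramolecular cyclopropanation of diazo keto ester 13 onto a Z-alkene, which is needed for the endo propenyl group. With a Z-alkene, allylic strain holds C11–H in the alkene plane, so the carbenoid must add on the face opposite the C11 silyloxy group. A silyloxy group with the natural C11 configuration would therefore direct the cyclopropane to the wrong face. The ether is consequently installed syn to the C12 methyl (11-epi) by a (Z)-crotylboration of ynal 4, and it is corrected later as described above. The chain is extended from the vinyl group of 7 by hydroboration, oxidation and a decarboxylative Claisen condensation.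

**Enal (20 ⇐ 18 ⇐ 17 ⇐ 15).** The Z-trisubstituted alkene is set by a Z-selective phosphonate olefination of aldehyde 17, made from propane-1,3-diol 15.

## Alternatives that were turned down

**Alternative 1: chromium-mediated closure at C6–C7.**
- *Disconnection and key step:* The oxonane is cut between C6 and C7. The open precursor A2 carries a C7 alkenyl iodide and a C6 aldehyde. CrCl2 with catalytic NiCl2 would convert the iodide into an alkenylchromium species that adds to the aldehyde and gives the tetracyclic allylic alcohol A1.
- *For:* The exocyclic methylene is formed directly in the ring-closing step, with no acid treatment and no trisubstituted ring alkene. The reaction tolerates both esters and is well suited to medium rings. On these two points it is stronger than the chosen route, which needs a metathesis to a trisubstituted alkene and an acidic protodesilylation.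
- *Against:* A1 has a C6 hydroxyl that the target lacks. Removing an allylic alcohol next to a 1,1-disubstituted alkene (radical or hydride methods) risks moving the double bond, costs at least two steps and creates a stereocentre only to delete it. The disconnection also says nothing about the ten core stereocentres; A2 would have to be assembled linearly with every one of them in place, and stoichiometric chromium at high dilution is needed.
- *Comparison:* The chosen strategy offers a convergent step that creates the tetrahydrofuran and three stereocentres, and no superfluous oxygen.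

**Alternative 2: Baeyer–Villiger ring expansion to the oxepane.**
- *Disconnection and key step:* The O–C3 bond is traced to the decalone A4. A peracid would insert oxygen between the C16 carbonyl carbon and the quaternary C3, giving the seven-membered lactone A3.
- *For:* The more substituted carbon migrates with retention, so C3 would be set in a carbocycle where its control is routine and no seven-membered ring closure is needed. On certainty of the C3 configuration this is stronger than an epoxidation whose facial selectivity must be controlled.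
- *Against:* A3 is a lactone without the C17 methyl. C16 must be reduced to a methylene and C15 methylated on a seven-membered enolate of uncertain facial bias. The peracid forbids free alkenes, so C7 must be a masked ketone and methylenated later. The C11 benzyl ether calls for a deprotection that is awkward once the exocyclic alkene is present. The C4 oxygen and the whole tricyclic carbocycle A4 must be made beforehand.
- *Comparison:* The chosen route obtains C3–O and C4–O from one alkene in one operation and carries fewer redox corrections.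

**Alternative 3: oxonium ylide [2,3] rearrangement.**
- *Disconnection and key step:* The O–C9 and C8–C9 bonds are cut. The diazoketone A6 would give a copper carbenoid with Cu(CF3COCHCOCF3)2. The tetrahydropyran oxygen captures it, and a [2,3] shift onto the allylsilane-bearing alkenyl group expands the ring to the bicyclic ketone A5.
- *For:* One step forms both the tetrahydrofuranone and the nine-membered ring, with the C3/C4 oxygens and the allylsilane already present. For the medium ring this is the most direct of all the options and avoids a late metathesis.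
- *Against:* A5 lacks the cyclohexane. C1, C10, C11, C12 and C14 and the oxepane would have to be built afterwards onto the C10 ketone and the C1 methylene, a long annulation with five stereocentres set late on a flexible bicycle. A competing [1,2] shift and the geometry of the new ring alkene are further uncertainties.
- *Comparison:* The chosen route brings the cyclohexane stereocentres in with the cyclopropane and fixes C1/C2/C9 relative to them in the same step.

Key step: step 16

Remark on the chemistry: (R)-2-hydroxyoctanoic acid (35) is taken to be purchasable; otherwise it is one step from (R)-2-aminooctanoic acid by nitrous acid deamination with retention.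

Remark on the chemistry: the C11 silyl ether is carried in the configuration opposite to the target from 5 to 32 (reason in the cyclopropane paragraph) and is corrected in steps 26 and 27.

## Route

### Cyclopropane fragment (steps 1–10)

Step 1
Reactants: 1 prop-2-yn-1-ol; 2 (E)-1-bromoprop-1-ene
Product: 3 (E)-hex-4-en-2-yn-1-ol
Conditions: Pd(PPh3)2Cl2 (2 mol %), CuI (4 mol %), i-Pr2NH, THF, rt
Reagents that add atoms: none
Why: Sonogashira coupling of a terminal alkyne with an alkenyl bromide; oxidative addition and reductive elimination retain the E geometry.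

Step 2
Reactants: 3 (E)-hex-4-en-2-yn-1-ol
Product: 4 (E)-hex-4-en-2-ynal
Conditions: activated MnO2, CH2Cl2, rt; filtered solution used directly
Reagents that add atoms: none
Why: MnO2 oxidises propargylic alcohols selectively and leaves the enyne untouched; the volatile ynal is not concentrated.

Step 3
Reactants: 4 (E)-hex-4-en-2-ynal
Product: 5 (3S,4R,7E)-3-methylnona-1,7-dien-5-yn-4-ol
Conditions: cis-but-2-ene, KOt-Bu, n-BuLi, THF, −78 → −45 °C; (+)-Ipc2BOMe [from (−)-α-pinene], −78 °C; BF3·OEt2; then 4, −78 °C; NaOH, H2O2
Reagents that add atoms: cis-but-2-ene, C/C=C\C (delivered as the (Z)-crotylborane made in the flask)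
Why: Brown (Z)-crotylboration through a chair six-membered transition state turns the Z geometry into the syn C11–O/C12–Me relationship; the isopinocampheyl groups from (−)-α-pinene should direct addition to the Re face of the aldehyde, giving (4R). C12 is thereby set as in the target and C11 deliberately opposite to it.

Step 4
Reactants: 5 (3S,4R,7E)-3-methylnona-1,7-dien-5-yn-4-ol
Product: 6 tert-butyl(dimethyl){[(3S,4R,7E)-3-methylnona-1,7-dien-5-yn-4-yl]oxy}silane
Conditions: TBSCl, imidazole, DMF, rt
Reagents that add atoms: tert-butyl(chloro)dimethylsilane, CC(C)(C)[Si](C)(C)Cl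
Why: Standard silylation of a secondary propargylic alcohol; the bulky ether later steers the cyclopropanation.

Step 5
Reactants: 6 tert-butyl(dimethyl){[(3S,4R,7E)-3-methylnona-1,7-dien-5-yn-4-yl]oxy}silane
Product: 7 tert-butyl(dimethyl){[(3S,4S,5Z,7E)-3-methylnona-1,5,7-trien-4-yl]oxy}silane
Conditions: Zn dust activated with Cu(OAc)2 and AgNO3, MeOH/H2O (1:1), rt
Reagents that add atoms: none
Why: Boland reduction: activated zinc reduces only the conjugated triple bond, delivering two hydrogens syn to give the Z alkene; the isolated vinyl group and the E alkene are not touched.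

Step 6
Reactants: 7 tert-butyl(dimethyl){[(3S,4S,5Z,7E)-3-methylnona-1,5,7-trien-4-yl]oxy}silane
Product: 9 (3S,4R,5Z,7E)-4-[tert-butyl(dimethyl)silyl]oxy-3-methylnona-5,7-dien-1-ol, via alkylborane 8 (not isolated)
Conditions: 9-BBN, THF, 0 °C → rt; then aq. NaOH, H2O2, 0 °C
Reagents that add atoms: hydrogen peroxide, OO
Why: 9-BBN hydroborates the monosubstituted terminal alkene far faster than the conjugated, hindered 1,2-disubstituted diene, with boron on the terminal carbon; oxidation replaces boron by hydroxyl.

Step 7
Reactants: 9 (3S,4R,5Z,7E)-4-[tert-butyl(dimethyl)silyl]oxy-3-methylnona-5,7-dien-1-ol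
Product: 10 (3S,4R,5Z,7E)-4-[tert-butyl(dimethyl)silyl]oxy-3-methylnona-5,7-dienoic acid
Conditions: TEMPO (cat.), PhI(OAc)2, MeCN/H2O (1:1), rt
Reagents that add atoms: water, O
Why: Oxoammonium oxidation through the aldehyde hydrate to the acid at neutral pH, which spares the silyl ether and the Z,E-diene.

Step 8
Reactants: 10 (3S,4R,5Z,7E)-4-[tert-butyl(dimethyl)silyl]oxy-3-methylnona-5,7-dienoic acid
Product: 12 methyl (5S,6R,7Z,9E)-6-[tert-butyl(dimethyl)silyl]oxy-5-methyl-3-oxoundeca-7,9-dienoate, via acyl imidazolide 11 (not isolated)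
Conditions: 1,1′-carbonyldiimidazole, THF, rt; then KO2CCH2CO2Me/MgCl2 (premixed, THF, 50 °C), rt → 40 °C; aq. citric acid
Reagents that add atoms: potassium methyl malonate, [K+].[O-]C(=O)CC(=O)OC
Why: Masamune–Brooks decarboxylative Claisen condensation: the magnesium malonate is C-acylated by the imidazolide and loses CO2; the carbon α to the acyl group is a methylene, so nothing can epimerise.

Step 9
Reactants: 12 methyl (5S,6R,7Z,9E)-6-[tert-butyl(dimethyl)silyl]oxy-5-methyl-3-oxoundeca-7,9-dienoate
Product: 13 methyl (5S,6R,7Z,9E)-6-[tert-butyl(dimethyl)silyl]oxy-2-diazo-5-methyl-3-oxoundeca-7,9-dienoate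
Conditions: 4-acetamidobenzenesulfonyl azide, Et3N, MeCN, 0 °C → rt
Reagents that add atoms: 4-acetamidobenzenesulfonyl azide, CC(=O)Nc1ccc(cc1)S(=O)(=O)N=[N+]=[N-]
Why: Regitz diazo transfer to the active methylene of a β-keto ester.

Step 10
Reactants: 13 methyl (5S,6R,7Z,9E)-6-[tert-butyl(dimethyl)silyl]oxy-2-diazo-5-methyl-3-oxoundeca-7,9-dienoate
Product: 14 methyl (1R,4S,5R,6R,7S)-5-[tert-butyl(dimethyl)silyl]oxy-4-methyl-2-oxo-7-[(E)-prop-1-enyl]bicyclo[4.1.0]heptane-1-carboxylate (propenyl endo; silyloxy trans and methyl cis to the cyclopropane)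
Conditions: bis(N-tert-butylsalicylaldiminato)copper (5 mol %), toluene, 90 °C, slow addition of 13
Reagents that add atoms: none
Why: Intramolecular cyclopropanation by the copper carbenoid onto the proximal Z alkene (six-membered ring); syn addition makes the propenyl group endo. Allylic strain of the Z alkene holds C11–H in the alkene plane, so the tether and the carbenoid reach the face opposite the silyloxy group, which fixes C1, C9 and C10 relative to C12. A copper rather than a dirhodium catalyst is chosen to suppress insertion into the activated C11–H bond.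

### Enal fragment (steps 11–15)

Step 11
Reactants: 15 propane-1,3-diol
Product: 16 3-(triisopropylsilyloxy)propan-1-ol
Conditions: NaH (1.0 equiv), THF, 0 °C → rt; then TIPSCl
Reagents that add atoms: chlorotri(propan-2-yl)silane, CC(C)[Si](Cl)(C(C)C)C(C)C
Why: The sparingly soluble monosodium alkoxide of the symmetric diol is silylated once.

Step 12
Reactants: 16 3-(triisopropylsilyloxy)propan-1-ol
Product: 17 3-(triisopropylsilyloxy)propanal
Conditions: TEMPO (cat.), PhI(OAc)2, CH2Cl2, rt
Reagents that add atoms: none
Why: Oxoammonium oxidation stops at the aldehyde when water is absent.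

Step 13
Reactants: 17 3-(triisopropylsilyloxy)propanal
Product: 18 methyl (Z)-2-methyl-5-(triisopropylsilyloxy)pent-2-enoate
Conditions: methyl 2-[bis(2,2,2-trifluoroethoxy)phosphoryl]propanoate, KN(SiMe3)2, 18-crown-6, THF, −78 °C
Reagents that add atoms: methyl 2-[bis(2,2,2-trifluoroethoxy)phosphoryl]propanoate, COC(=O)C(C)P(=O)(OCC(F)(F)F)OCC(F)(F)F
Why: Still–Gennari olefination: the electron-poor phosphonate and the dissociated potassium enolate make elimination from the kinetic adduct fast, which gives the Z trisubstituted enoate.

Step 14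
Reactants: 18 methyl (Z)-2-methyl-5-(triisopropylsilyloxy)pent-2-enoate
Product: 19 (Z)-2-methyl-5-(triisopropylsilyloxy)pent-2-en-1-ol
Conditions: i-Bu2AlH (2.2 equiv), CH2Cl2, −78 °C; Rochelle salt
Reagents that add atoms: none
Why: 1,2-Reduction of the enoate to the allylic alcohol leaves the alkene geometry intact.

Step 15
Reactants: 19 (Z)-2-methyl-5-(triisopropylsilyloxy)pent-2-en-1-ol
Product: 20 (Z)-2-methyl-5-(triisopropylsilyloxy)pent-2-enal
Conditions: activated MnO2, CH2Cl2, 0 °C → rt; used at once
Reagents that add atoms: none
Why: Neutral allylic oxidation keeps the Z geometry; the enal is used immediately because Z α-methyl enals isomerise on storage or with acid.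

### Key step (step 16)

Step 16
Reactants: 14 methyl (1R,4S,5R,6R,7S)-5-[tert-butyl(dimethyl)silyl]oxy-4-methyl-2-oxo-7-[(E)-prop-1-enyl]bicyclo[4.1.0]heptane-1-carboxylate; 20 (Z)-2-methyl-5-(triisopropylsilyloxy)pent-2-enal
Product: 21 methyl 7-[tert-butyl(dimethyl)silyl]oxy-6-methyl-4-oxo-1-[(E)-prop-1-enyl]-3-[(Z)-5-(triisopropylsilyloxy)pent-2-en-2-yl]hexahydroisobenzofuran-3a(1H)-carboxylate (asbestinin numbering: cis-fused, C1 ester, C14 ketone, C2 and C9 arms cis, C11 silyloxy epimeric to the target)
Conditions: Sn(OTf)2 (10 mol %), 4 Å molecular sieves, ClCH2CH2Cl, 0 °C → rt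
Reagents that add atoms: none
Why: Tin bis(triflate) chelates the ketone and ester oxygens of 14 and polarises the C1–C9 bond, the only cyclopropane bond flanked by the alkenyl donor and both acceptors. The carbonyl oxygen of 20 then attacks C9 from the side opposite C1 (substitution with inversion), giving a tin enolate tethered to an oxocarbenium ion. The C1 enolate adds to the oxocarbenium carbon C2 and closes the tetrahydrofuran by an aldol-type attack that is formally 5-endo-trig on the C2=O+ bond, the usual mode for enolate–oxocarbenium closures. The closest known reaction type is the Lewis acid-catalysed formal [3+2] annulation of donor–acceptor cyclopropanes with aldehydes to 2,5-cis tetrahydrofurans. C9 is controlled by the stereospecific opening of the endo-alkenyl cyclopropane. C2 is controlled by an envelope transition state with the alkenyl residue of the (E)-oxocarbenium ion pseudo-equatorial, hence cis to C8. C1 can bond only on the face to which the C9–O–C2 tether is attached, so the ring fusion is cis and the ester sits where H1 will be. The step needs cleavage of C1–C9 rather than C1–C10, capture at C2 rather than at the remote end of the conjugated cation, and retention of the Z alkene; fast intramolecular collapse of the ion pair, a catalytic amount of Lewis acid and low temperature should secure these.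

### Elaboration of the core (steps 17–27)

Step 17
Reactants: 21 keto ester from step 16
Product: 22 the corresponding cis-fused C14 ketone with hydrogen at C1
Conditions: LiCl, H2O (2 equiv), DMSO, 130 °C
Reagents that add atoms: none
Why: Krapcho dealkoxycarbonylation (chloride attack at the ester methyl, loss of CO2); protonation of the enolate at C1 should give the cis-fused bicycle, which is also the more stable one at this epimerisable centre. β-Elimination of the ring oxygen is disfavoured because the C2–O bond lies close to the enolate plane.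

Step 18
Reactants: 22 C14 ketone
Product: 23 C14 alcohol (hydroxyl cis to the C2 arm)
Conditions: NaBH4, MeOH, 0 °C
Reagents that add atoms: none
Why: Hydride should add anti to the C2 arm; the C14 configuration is erased in step 20, so this selectivity is not required.

Step 19
Reactants: 23 C14 alcohol
Product: 24 C14 iodide (iodine trans to the C2 arm)
Conditions: I2, PPh3, imidazole, toluene, 60 °C
Reagents that add atoms: iodine, II
Why: Appel-type iodination with inversion gives the secondary iodide needed as radical precursor.

Step 20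
Reactants: 24 C14 iodide
Product: 25 C14 isopropenyl compound (14S, isopropenyl trans to the C2 arm)
Conditions: isopropenylmagnesium bromide, Fe(acac)3 (5 mol %), TMEDA, hexamethylenetetramine, THF, 0 °C
Reagents that add atoms: isopropenylmagnesium bromide, CC(=C)[Mg]Br
Why: Iron-catalysed Kumada-type coupling of a secondary alkyl iodide with an alkenyl Grignard reagent; it runs through the C14 radical, which should be captured anti to the vicinal C2 arm whatever the iodide configuration, placing carbon rather than hydrogen on the open face.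

Step 21
Reactants: 25 C14 isopropenyl compound
Product: 27 C16 primary alcohol (15S), via alkylborane 26 (not isolated)
Conditions: 9-BBN, THF, 0 °C → rt; then aq. NaOH, H2O2, 0 °C
Reagents that add atoms: hydrogen peroxide, OO
Why: 9-BBN reacts with the 1,1-disubstituted alkene much faster than with the propenyl or the trisubstituted alkene. In the rotamer favoured by allylic strain (C14–H in the plane of C15=C16), boron approaches the face flanked by the C13 methylene and away from the C1 methine, which should give 15S.

Step 22
Reactants: 27 C16 primary alcohol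
Product: 29 oxepane alcohol (tricyclic core with C3–O–C16 ether and free C4 hydroxyl, 3R,4S), via epoxide 28 (not isolated)
Conditions: enantiomer of the fructose-derived Shi ketone (from L-sorbose, 30 mol %), Oxone (2KHSO5·KHSO4·K2SO4), K2CO3, Bu4NHSO4, MeCN/CH2(OMe)2/aq. Na2B4O7 buffer, 0 °C; crude product, camphorsulfonic acid (10 mol %), CH2Cl2, 0 °C
Reagents that add atoms: potassium peroxymonosulfate, [K+].[O-]S(=O)(=O)OO
Why: Shi epoxidation of the most electron-rich alkene. Allylic strain of the Z alkene keeps C2–H in the alkene plane, and the dioxirane should add anti to the ring oxygen, a preference that the chosen ketone enantiomer reinforces according to the spiro transition-state model. Under acid catalysis the C16 hydroxyl then opens the epoxide at the tertiary C3 with inversion (7-exo-tet), setting C3 and leaving the C4 hydroxyl anti to the new C3–O bond.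

Step 23
Reactants: 29 oxepane alcohol
Product: 30 C4 acetate
Conditions: Ac2O, DMAP, pyridine, CH2Cl2, rt
Reagents that add atoms: acetic anhydride, CC(=O)OC(C)=O
Why: Acylation of the only free hydroxyl; DMAP overcomes hindrance from the adjacent quaternary C3.

Step 24
Reactants: 30 C4 acetate
Product: 31 C6,C11 diol (11-epi)
Conditions: HF (48 % aq.), MeCN, 0 °C → rt
Reagents that add atoms: none
Why: Acidic fluoride removes both silyl ethers without the acetyl migration that basic fluoride could cause.

Step 25
Reactants: 31 C6,C11 diol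
Product: 32 C6 iodide with free 11-epi hydroxyl
Conditions: I2, PPh3, imidazole, CH2Cl2, 0 °C
Reagents that add atoms: iodine, II
Why: The primary hydroxyl reacts selectively; the secondary C11 hydroxyl, flanked by two substituted carbons, should be inert at 0 °C.

Step 26
Reactants: 32 C6 iodide with free 11-epi hydroxyl
Product: 33 C11 ketone
Conditions: Dess–Martin periodinane, NaHCO3, CH2Cl2, 0 °C → rt
Reagents that add atoms: none
Why: Buffered, non-basic oxidation that should not epimerise C10 or C12 and tolerates the primary iodide.

Step 27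
Reactants: 33 C11 ketone
Product: 34 C11 alcohol with the natural (11S) configuration
Conditions: NaBH4, CeCl3·7H2O, MeOH/CH2Cl2, −78 °C
Reagents that add atoms: none
Why: Hydride should attack from the face bearing H10 and H12 (axial attack, anti to C9 and to the C12 methyl), giving the equatorial hydroxyl cis to both neighbours; CeCl3 suppresses enolisation, and the iodide and acetate are unaffected at this temperature.

### Side chain and completion (steps 28–33)

Step 28
Reactants: 35 (R)-2-hydroxyoctanoic acid
Product: 37 (R)-2-[tert-butyl(dimethyl)silyl]oxyoctanoic acid, via silyl ester 36 (not isolated)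
Conditions: TBSCl (2.2 equiv), imidazole, DMF, rt; then K2CO3, MeOH/THF/H2O, rt; pH 4
Reagents that add atoms: tert-butyl(chloro)dimethylsilane, CC(C)(C)[Si](C)(C)Cl
Why: Both oxygens are silylated and the labile silyl ester is then cleaved selectively; the stereocentre is not involved.

Step 29
Reactants: 34 C11 alcohol (11S); 37 (R)-2-[tert-butyl(dimethyl)silyl]oxyoctanoic acid
Product: 38 C11 (R)-2-silyloxyoctanoate bearing the C6 iodide
Conditions: EDC·HCl, DMAP (0.3 equiv), CH2Cl2, 0 °C → rt
Reagents that add atoms: none
Why: Steglich esterification; the low DMAP loading limits racemisation of the α-silyloxy acid and alkylation of the base by the primary iodide.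

Step 30
Reactants: 38 C11 ester with C6 iodide
Product: 40 metathesis precursor with the 2-(trimethylsilylmethyl)allyl unit on C6, via alkylzinc iodide 39 (not isolated)
Conditions: Zn dust, LiCl, THF, 35 °C; then (2-bromoallyl)trimethylsilane, Pd(OAc)2 (5 mol %), SPhos (10 mol %), THF, rt
Reagents that add atoms: (2-bromoallyl)trimethylsilane, C=C(Br)C[Si](C)(C)C
Why: LiCl-promoted zinc insertion into the primary C–I bond tolerates both esters, and the Negishi sp3–sp2 coupling attaches C7 with its 1,1-disubstituted alkene and silylmethyl group.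

Step 31
Reactants: 40 metathesis precursor
Product: 41 tetracyclic allylsilane with the ring-cis C7=C8 alkene
Conditions: second-generation Grubbs catalyst RuCl2(=CHPh)(PCy3)(H2IMes) (15 mol %), toluene (1 mM), 80 °C
Reagents that add atoms: none
Why: Ring-closing metathesis: the ruthenium carbene should load at the propenyl group and close onto the 1,1-disubstituted alkene with loss of propene. The cis C2/C9 arms, the quaternary C3 and the oxepane hold the chain ends together, and only the ring-cis alkene fits a nine-membered ring.

Step 32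
Reactants: 41 tetracyclic allylsilane
Product: 42 O-silylated target with the exocyclic C7=C19 alkene
Conditions: CF3CO2H (3 equiv), CH2Cl2, −20 → 0 °C
Reagents that add atoms: none
Why: Protodesilylation of an allylsilane: protonation at C8 gives the β-silyl cation at C7, and loss of silicon places the double bond exocyclic with no regiochemical alternative.

Step 33
Reactants: 42 O-silylated target
Product: 43 CNP0132024.3
Conditions: HF·pyridine, pyridine, THF, 0 °C → rt
Reagents that add atoms: none
Why: Buffered fluoride removes the α-silyl ether without touching either ester or the exocyclic alkene.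

## Compound list

1 | prop-2-yn-1-ol | C#CCO | starting material
2 | (E)-1-bromoprop-1-ene | C/C=C/Br | starting material
3 | (E)-hex-4-en-2-yn-1-ol | C/C=C/C#CCO | intermediate
4 | (E)-hex-4-en-2-ynal | C/C=C/C#CC=O | intermediate
5 | (3S,4R,7E)-3-methylnona-1,7-dien-5-yn-4-ol | C/C=C/C#C[C@H](O)[C@@H](C)C=C | intermediate
6 | tert-butyl(dimethyl){[(3S,4R,7E)-3-methylnona-1,7-dien-5-yn-4-yl]oxy}silane | C/C=C/C#C[C@H](O[Si](C)(C)C(C)(C)C)[C@@H](C)C=C | intermediate
7 | tert-butyl(dimethyl){[(3S,4S,5Z,7E)-3-methylnona-1,5,7-trien-4-yl]oxy}silane | C/C=C/C=C\[C@H](O[Si](C)(C)C(C)(C)C)[C@@H](C)C=C | intermediate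
8 | B-alkyl-9-borabicyclo[3.3.1]nonane from 7 (boron on the terminal carbon) | C/C=C/C=C\[C@H](O[Si](C)(C)C(C)(C)C)[C@@H](C)CCB1C2CCCC1CCC2 | intermediate
9 | (3S,4R,5Z,7E)-4-[tert-butyl(dimethyl)silyl]oxy-3-methylnona-5,7-dien-1-ol | C/C=C/C=C\[C@H](O[Si](C)(C)C(C)(C)C)[C@@H](C)CCO | intermediate
10 | (3S,4R,5Z,7E)-4-[tert-butyl(dimethyl)silyl]oxy-3-methylnona-5,7-dienoic acid | C/C=C/C=C\[C@H](O[Si](C)(C)C(C)(C)C)[C@@H](C)CC(=O)O | intermediate
11 | acyl imidazolide of 10 | C/C=C/C=C\[C@H](O[Si](C)(C)C(C)(C)C)[C@@H](C)CC(=O)n1ccnc1 | intermediate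
12 | methyl (5S,6R,7Z,9E)-6-[tert-butyl(dimethyl)silyl]oxy-5-methyl-3-oxoundeca-7,9-dienoate | C/C=C/C=C\[C@H](O[Si](C)(C)C(C)(C)C)[C@@H](C)CC(=O)CC(=O)OC | intermediate
13 | methyl (5S,6R,7Z,9E)-6-[tert-butyl(dimethyl)silyl]oxy-2-diazo-5-methyl-3-oxoundeca-7,9-dienoate | C/C=C/C=C\[C@H](O[Si](C)(C)C(C)(C)C)[C@@H](C)CC(=O)C(=[N+]=[N-])C(=O)OC | intermediate
14 | methyl (1R,4S,5R,6R,7S)-5-[tert-butyl(dimethyl)silyl]oxy-4-methyl-2-oxo-7-[(E)-prop-1-enyl]bicyclo[4.1.0]heptane-1-carboxylate | C/C=C/[C@H]1[C@H]2[C@H](O[Si](C)(C)C(C)(C)C)[C@@H](C)CC(=O)[C@@]12C(=O)OC | intermediate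
15 | propane-1,3-diol | OCCCO | starting material
16 | 3-(triisopropylsilyloxy)propan-1-ol | OCCCO[Si](C(C)C)(C(C)C)C(C)C | intermediate
17 | 3-(triisopropylsilyloxy)propanal | O=CCCO[Si](C(C)C)(C(C)C)C(C)C | intermediate
18 | methyl (Z)-2-methyl-5-(triisopropylsilyloxy)pent-2-enoate | COC(=O)/C(C)=C\CCO[Si](C(C)C)(C(C)C)C(C)C | intermediate
19 | (Z)-2-methyl-5-(triisopropylsilyloxy)pent-2-en-1-ol | OC/C(C)=C\CCO[Si](C(C)C)(C(C)C)C(C)C | intermediate
20 | (Z)-2-methyl-5-(triisopropylsilyloxy)pent-2-enal | O=C/C(C)=C\CCO[Si](C(C)C)(C(C)C)C(C)C | intermediate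
21 | cis-fused hydroisobenzofuranone keto ester (C1 CO2Me, C14 ketone, C2 (Z)-alkenyl arm, C9 (E)-propenyl, 11-epi silyl ether) | C/C=C/[C@H]1O[C@@H](/C(C)=C\CCO[Si](C(C)C)(C(C)C)C(C)C)[C@]2(C(=O)OC)C(=O)C[C@H](C)[C@@H](O[Si](C)(C)C(C)(C)C)[C@H]12 | intermediate
22 | cis-fused C14 ketone (C1–H) | C/C=C/[C@H]1O[C@@H](/C(C)=C\CCO[Si](C(C)C)(C(C)C)C(C)C)[C@@H]2C(=O)C[C@H](C)[C@@H](O[Si](C)(C)C(C)(C)C)[C@H]12 | intermediate
23 | C14 alcohol (hydroxyl cis to the C2 arm) | C/C=C/[C@H]1O[C@@H](/C(C)=C\CCO[Si](C(C)C)(C(C)C)C(C)C)[C@@H]2[C@H](O)C[C@H](C)[C@@H](O[Si](C)(C)C(C)(C)C)[C@H]12 | intermediate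
24 | C14 iodide (iodine trans to the C2 arm) | C/C=C/[C@H]1O[C@@H](/C(C)=C\CCO[Si](C(C)C)(C(C)C)C(C)C)[C@@H]2[C@@H](I)C[C@H](C)[C@@H](O[Si](C)(C)C(C)(C)C)[C@H]12 | intermediate
25 | C14 isopropenyl compound (14S) | C/C=C/[C@H]1O[C@@H](/C(C)=C\CCO[Si](C(C)C)(C(C)C)C(C)C)[C@@H]2[C@@H](C(C)=C)C[C@H](C)[C@@H](O[Si](C)(C)C(C)(C)C)[C@H]12 | intermediate
26 | B-alkyl-9-borabicyclo[3.3.1]nonane from 25 (boron on C16) | C/C=C/[C@H]1O[C@@H](/C(C)=C\CCO[Si](C(C)C)(C(C)C)C(C)C)[C@@H]2[C@@H]([C@H](C)CB3C4CCCC3CCC4)C[C@H](C)[C@@H](O[Si](C)(C)C(C)(C)C)[C@H]12 | intermediate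
27 | C16 primary alcohol (15S) | C/C=C/[C@H]1O[C@@H](/C(C)=C\CCO[Si](C(C)C)(C(C)C)C(C)C)[C@@H]2[C@@H]([C@H](C)CO)C[C@H](C)[C@@H](O[Si](C)(C)C(C)(C)C)[C@H]12 | intermediate
28 | C3–C4 epoxide of 27 (oxygen on the face anti to the ring oxygen) | C/C=C/[C@H]1O[C@@H]([C@@]3(C)O[C@H]3CCO[Si](C(C)C)(C(C)C)C(C)C)[C@@H]2[C@@H]([C@H](C)CO)C[C@H](C)[C@@H](O[Si](C)(C)C(C)(C)C)[C@H]12 | intermediate
29 | oxepane alcohol (C3–O–C16 ether, free C4 hydroxyl) | CC(C)[Si](C(C)C)(C(C)C)OCC[C@H](O)[C@@]2(C)OC[C@@H](C)[C@H]3C[C@H](C)[C@@H](O[Si](C)(C)C(C)(C)C)[C@H]4[C@@H]3[C@H]2O[C@@H]4/C=C/C | intermediate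
30 | C4 acetate of 29 | CC(C)[Si](C(C)C)(C(C)C)OCC[C@H](OC(C)=O)[C@@]2(C)OC[C@@H](C)[C@H]3C[C@H](C)[C@@H](O[Si](C)(C)C(C)(C)C)[C@H]4[C@@H]3[C@H]2O[C@@H]4/C=C/C | intermediate
31 | C6,C11 diol (11-epi) | OCC[C@H](OC(C)=O)[C@@]2(C)OC[C@@H](C)[C@H]3C[C@H](C)[C@@H](O)[C@H]4[C@@H]3[C@H]2O[C@@H]4/C=C/C | intermediate
32 | C6 iodide with free 11-epi hydroxyl | ICC[C@H](OC(C)=O)[C@@]2(C)OC[C@@H](C)[C@H]3C[C@H](C)[C@@H](O)[C@H]4[C@@H]3[C@H]2O[C@@H]4/C=C/C | intermediate
33 | C11 ketone | ICC[C@H](OC(C)=O)[C@@]2(C)OC[C@@H](C)[C@H]3C[C@H](C)C(=O)[C@H]4[C@@H]3[C@H]2O[C@@H]4/C=C/C | intermediate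
34 | C11 alcohol (11S, natural) | ICC[C@H](OC(C)=O)[C@@]2(C)OC[C@@H](C)[C@H]3C[C@H](C)[C@H](O)[C@H]4[C@@H]3[C@H]2O[C@@H]4/C=C/C | intermediate
35 | (R)-2-hydroxyoctanoic acid | CCCCCC[C@@H](O)C(=O)O | starting material
36 | tert-butyldimethylsilyl (R)-2-[tert-butyl(dimethyl)silyl]oxyoctanoate | CCCCCC[C@@H](O[Si](C)(C)C(C)(C)C)C(=O)O[Si](C)(C)C(C)(C)C | intermediate
37 | (R)-2-[tert-butyl(dimethyl)silyl]oxyoctanoic acid | CCCCCC[C@@H](O[Si](C)(C)C(C)(C)C)C(=O)O | intermediate
38 | C11 (R)-2-silyloxyoctanoate with C6 iodide | ICC[C@H](OC(C)=O)[C@@]2(C)OC[C@@H](C)[C@H]3C[C@H](C)[C@H](OC(=O)[C@H](O[Si](C)(C)C(C)(C)C)CCCCCC)[C@H]4[C@@H]3[C@H]2O[C@@H]4/C=C/C | intermediate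
39 | C6 alkylzinc iodide from 38 | I[Zn]CC[C@H](OC(C)=O)[C@@]2(C)OC[C@@H](C)[C@H]3C[C@H](C)[C@H](OC(=O)[C@H](O[Si](C)(C)C(C)(C)C)CCCCCC)[C@H]4[C@@H]3[C@H]2O[C@@H]4/C=C/C | intermediate
40 | metathesis precursor (2-(trimethylsilylmethyl)allyl unit on C6, propenyl on C9) | C[Si](C)(C)CC(=C)CC[C@H](OC(C)=O)[C@@]2(C)OC[C@@H](C)[C@H]3C[C@H](C)[C@H](OC(=O)[C@H](O[Si](C)(C)C(C)(C)C)CCCCCC)[C@H]4[C@@H]3[C@H]2O[C@@H]4/C=C/C | intermediate
41 | tetracyclic allylsilane (ring-cis C7=C8, CH2SiMe3 on C7) | C1C[C@H](OC(C)=O)[C@@]2(C)OC[C@@H](C)[C@H]3C[C@H](C)[C@H](OC(=O)[C@H](O[Si](C)(C)C(C)(C)C)CCCCCC)[C@H]4[C@@H]3[C@H]2O[C@@H]4/C=C\1C[Si](C)(C)C | intermediate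
42 | O-silylated target (exocyclic C7=C19) | C=C1CC[C@H](OC(C)=O)[C@@]2(C)OC[C@@H](C)[C@H]3C[C@H](C)[C@H](OC(=O)[C@H](O[Si](C)(C)C(C)(C)C)CCCCCC)[C@H]4[C@@H]3[C@H]2O[C@@H]4C1 | intermediate
43 | CNP0132024.3 | C=C1CC[C@H](OC(C)=O)[C@@]2(C)OC[C@@H](C)[C@H]3C[C@H](C)[C@H](OC(=O)[C@H](O)CCCCCC)[C@H]4[C@@H]3[C@H]2O[C@@H]4C1 | target

## Step count and least certain steps

Total step count: 33. Longest linear sequence: 27 steps (steps 1–10, 16–27, 29–33).

**Step 16 (key step).** The Z geometry of C3=C4 may be eroded while the aldehyde is Lewis-acid activated or in the conjugated oxocarbenium ion. The cyclopropane may ionise to an allyl cation before the aldehyde attacks, which would erase the C9 information or lead to attack at the far allyl terminus. Traces of triflic acid may cleave silyl ethers. Fallback: the two bonds are made one after the other. It sets out from cyclopropane 14 and allylic alcohol 19. Lewis-acid ring opening of 14 by the hydroxyl of 19 at C9, with inversion (Yb(OTf)3, CH2Cl2), gives the C9 allyl ether keto ester F1. DDQ then removes hydride from the allylic ether methylene, and the keto ester enol traps the oxocarbenium ion, which comes back to the route at 21.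

**Step 20.** β-Hydride elimination or reduction of the hindered secondary alkyl–iron species may outrun coupling, and capture of the radical may occur on the wrong face. Fallback from iodide 24: copper-catalysed borylation (CuI, PPh3, LiOMe, B2pin2, DMF) gives the C14 pinacol boronate F2. Zweifel olefination (isopropenyllithium; I2; NaOMe) transfers C14 from boron to carbon with retention and comes back at 25.

**Step 21.** Facial selectivity at the isopropenyl group may be poor, since it rests on a rotamer preference, and some hydroboration of the propenyl group is possible. Fallback from iodide 24 through the same boronate F2, avoiding the alkene altogether. Lithiation–borylation with lithiated ethyl N,N-diisopropylcarbamate (s-BuLi with the sparteine enantiomer that leads to 15S) gives the secondary boronate F3 with reagent-controlled C15. Matteson homologation with chloromethyllithium gives the primary boronate F4, and oxidation (H2O2, NaOH) comes back at 27.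

**Step 22.** Epoxidation may take place on the wrong alkene face or at the propenyl group, and the seven-membered closure may be slow enough for a hydride shift of the activated epoxide to compete. Fallback from 27 by way of epoxide 28: dilute HClO4 in aqueous THF opens the epoxide at C3 with water, with inversion, to the triol F5. Tf2O and 2,6-lutidine at −78 °C then triflate only the primary C16 hydroxyl, and the tertiary C3 hydroxyl displaces the triflate, closing the oxepane with retention at C3 and coming back at 29.

**Step 27 (with step 26).** The axial C12 methyl next to the C11 ketone may epimerise, and hydride delivery may be less face-selective than expected. Fallback from alcohol 32 and acid 37: Mitsunobu esterification (PPh3, DIAD, toluene) inverts C11 while forming the ester and comes back at 38; no new compound is made.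

**Step 31.** Closure of a nine-membered ring onto a 1,1-disubstituted alkene may be slow, so that dimerisation, alkene isomerisation or catalyst decay compete. Fallback from iodide 38 through zinc reagent 39: Negishi coupling with vinyl bromide gives the terminal alkene F6, and ring-closing metathesis to a disubstituted alkene, a much easier closure, gives the oxonene F7. A Wacker oxidation (PdCl2(Quinox), AgSbF6, aq. t-BuOOH), in which oxygen goes to the alkene carbon remote from the C9 ether oxygen, gives the C7 ketone F8, and Wittig methylenation (Ph3P=CH2) comes back at 42.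

## Further compounds

F1 | step 16 | C9 allyl ether keto ester (ring-opened 14 carrying the (Z)-2-methyl-5-(triisopropylsilyloxy)pent-2-enyl ether at C9) | C/C=C/[C@@H](OC/C(C)=C\CCO[Si](C(C)C)(C(C)C)C(C)C)[C@H]1[C@H](O[Si](C)(C)C(C)(C)C)[C@@H](C)CC(=O)C1C(=O)OC
F2 | step 20 | C14 pinacol boronate | C/C=C/[C@H]1O[C@@H](/C(C)=C\CCO[Si](C(C)C)(C(C)C)C(C)C)[C@@H]2[C@@H](B3OC(C)(C)C(C)(C)O3)C[C@H](C)[C@@H](O[Si](C)(C)C(C)(C)C)[C@H]12
F3 | step 21 | C15 secondary pinacol boronate | C/C=C/[C@H]1O[C@@H](/C(C)=C\CCO[Si](C(C)C)(C(C)C)C(C)C)[C@@H]2[C@@H]([C@H](C)B3OC(C)(C)C(C)(C)O3)C[C@H](C)[C@@H](O[Si](C)(C)C(C)(C)C)[C@H]12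
F4 | step 21 | C16 primary pinacol boronate | C/C=C/[C@H]1O[C@@H](/C(C)=C\CCO[Si](C(C)C)(C(C)C)C(C)C)[C@@H]2[C@@H]([C@H](C)CB3OC(C)(C)C(C)(C)O3)C[C@H](C)[C@@H](O[Si](C)(C)C(C)(C)C)[C@H]12
F5 | step 22 | C3,C4,C16 triol | C/C=C/[C@H]1O[C@@H]([C@](C)(O)[C@@H](O)CCO[Si](C(C)C)(C(C)C)C(C)C)[C@@H]2[C@@H]([C@H](C)CO)C[C@H](C)[C@@H](O[Si](C)(C)C(C)(C)C)[C@H]12
F0 | step 27 | none | none
F6 | step 31 | C6 allyl compound (terminal C7=C19 alkene, no silicon) | C=CCC[C@H](OC(C)=O)[C@@]2(C)OC[C@@H](C)[C@H]3C[C@H](C)[C@H](OC(=O)[C@H](O[Si](C)(C)C(C)(C)C)CCCCCC)[C@H]4[C@@H]3[C@H]2O[C@@H]4/C=C/C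
F7 | step 31 | tetracyclic (Z)-C7=C8 oxonene | C1C[C@H](OC(C)=O)[C@@]2(C)OC[C@@H](C)[C@H]3C[C@H](C)[C@H](OC(=O)[C@H](O[Si](C)(C)C(C)(C)C)CCCCCC)[C@H]4[C@@H]3[C@H]2O[C@@H]4/C=C\1
F8 | step 31 | tetracyclic C7 ketone | O=C1CC[C@H](OC(C)=O)[C@@]2(C)OC[C@@H](C)[C@H]3C[C@H](C)[C@H](OC(=O)[C@H](O[Si](C)(C)C(C)(C)C)CCCCCC)[C@H]4[C@@H]3[C@H]2O[C@@H]4C1
A1 | alternative 1 | tetracyclic C6 allylic alcohol with C7 exocyclic methylene | C=C1[C@@H](O)C[C@H](O[Si](CC)(CC)CC)[C@@]2(C)OC[C@@H](C)[C@H]3C[C@H](C)[C@H](OC(=O)[C@H](O[Si](C)(C)C(C)(C)C)CCCCCC)[C@H]4[C@@H]3[C@H]2O[C@@H]4C1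
A2 | alternative 1 | open precursor with C6 aldehyde and C7 alkenyl iodide | O=CC[C@H](O[Si](CC)(CC)CC)[C@@]2(C)OC[C@@H](C)[C@H]3C[C@H](C)[C@H](OC(=O)[C@H](O[Si](C)(C)C(C)(C)C)CCCCCC)[C@H]4[C@@H]3[C@H]2O[C@@H]4CC(I)=C
A3 | alternative 2 | seven-membered lactone with the C3–O bond | O1CCOC12CC[C@H](O[Si](C)(C)C(C)(C)C)[C@@]3(C)OC(=O)C[C@H]5C[C@H](C)[C@H](OCc6ccccc6)[C@H]4[C@@H]5[C@H]3O[C@@H]4C2
A4 | alternative 2 | decalone with C16 ketone next to quaternary C3 | O1CCOC12CC[C@H](O[Si](C)(C)C(C)(C)C)[C@@]3(C)C(=O)C[C@H]5C[C@H](C)[C@H](OCc6ccccc6)[C@H]4[C@@H]5[C@H]3O[C@@H]4C2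
A5 | alternative 3 | 11-oxabicyclo[6.2.1]undecenone with C10 ketone and C6=C7 allylsilane | O=C1C[C@H]2O[C@@H]1C/C(C[Si](C)(C)C)=C\C[C@H](O[Si](C)(C)C(C)(C)C)[C@@]2(C)O[Si](CC)(CC)CC
A6 | alternative 3 | tetrahydropyranyl diazoketone with 2-(trimethylsilylmethyl)vinyl group | [N-]=[N+]=CC(=O)C[C@H]1O[C@@H](C(=C)C[Si](C)(C)C)C[C@H](O[Si](C)(C)C(C)(C)C)[C@@]1(C)O[Si](CC)(CC)CC
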